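**Retrosynthetic overview**
1. The target 14 is a depside. Its strategy rests on ring B (C1 carboxyl, C2–OH, C3–Cl, C4–OMe, C6–Me): with the carboxyl and methyl carbons, ring B is an eight-carbon 1,3,5,7-oxygenated chain in which chain C4 carries the chlorine and chain C5 the methoxy group as an enol ether.
2. Key disconnection: the ring B C1–C6 bond (chain C2–C7), made by aldol closure and aromatization of the open-chain aryl (Z)-4-chloro-5-methoxy-3,7-dioxooct-4-enoate 11. Ring B is the only ring formed, and it is formed last; ring A is bought as methyl orsellinate 8.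
3. The depside C–O bond is made before ring B exists, by capture of acylketene 9 (from dioxinone 7) at the 4-OH of 8 under neutral conditions.
4. The chain C4–C5 bond comes from γ-acylation of the dioxinone dienolate with a C7-ketal acetoacetyl donor 2. The ketal leaves chain C4 as the only doubly activated carbon for chlorination and chain C5 as the only enolizable ketone for O-methylation.

Key step: step 7

Assumption: the C4=C5 enol ether is drawn and named Z (C3 and C6 cis, acyl trans to methoxy, the usual preferred arrangement of β-alkoxy enones); any E isomer from step 4 is carried along, since this push–pull double bond is expected to equilibrate under the conditions of steps 6 and 7.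

**Route**

Step 1
Reactants: 1 ethyl 2-(2-methyl-1,3-dioxolan-2-yl)acetate
Product: 2 N-methoxy-N-methyl-2-(2-methyl-1,3-dioxolan-2-yl)acetamide
Conditions: MeNH(OMe)·HCl (1.5 equiv), i-PrMgCl (3 equiv), THF, −20 → 0 °C
Reagents that add atoms: N,O-dimethylhydroxylamine hydrochloride, CNOC.Cl
Why: Aminolysis of the ethyl ester by the chloromagnesium amide of N,O-dimethylhydroxylamine (N-methoxy-N-methylamide formation) is a standard acyl substitution that the dioxolane tolerates, and it gives an acyl donor that should resist over-addition and enolization in step 2.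

Step 2
Reactants: 2 N-methoxy-N-methyl-2-(2-methyl-1,3-dioxolan-2-yl)acetamide; 3 dioxinone 2,2,6-trimethyl-4H-1,3-dioxin-4-one
Product: 5 keto-dioxinone 2,2-dimethyl-6-[3-(2-methyl-1,3-dioxolan-2-yl)-2-oxopropyl]-4H-1,3-dioxin-4-one, via lithium dienolate 4 (not isolated)
Conditions: 3 (1.6 equiv), LiN(SiMe3)2 (1.6 equiv), THF, −78 °C; then 2, −78 → −20 °C; aq. NH4Cl
Reagents that add atoms: none
Why: The dienolate 4 reacts at its γ-carbon (the former 6-methyl group) in a Claisen-type acylation that forms the chain C4–C5 bond, and the chelated tetrahedral adduct of the N-methoxy-N-methylamide should persist until work-up so that the acidic product neither quenches the dienolate nor is acylated twice.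

Step 3
Reactants: 5 keto-dioxinone 2,2-dimethyl-6-[3-(2-methyl-1,3-dioxolan-2-yl)-2-oxopropyl]-4H-1,3-dioxin-4-one
Product: 6 chloro keto-dioxinone 6-[1-chloro-3-(2-methyl-1,3-dioxolan-2-yl)-2-oxopropyl]-2,2-dimethyl-4H-1,3-dioxin-4-one (racemic)
Conditions: MgCl2 (1.2 equiv), pyridine (2 equiv), CH2Cl2, 0 °C; then NCS (1.0 equiv), 0 °C
Reagents that add atoms: N-chlorosuccinimide, O=C1CCC(=O)N1Cl
Why: Soft enolization with MgCl2 and pyridine should engage only the chain C4 methylene, which lies between the C5 ketone and the dioxinone C6 and is the site that is C-acylated under these conditions, and electrophilic α-chlorination by one equivalent of NCS should then give the monochloride, because the C7 ketal leaves C6 only singly activated.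

Step 4
Reactants: 6 chloro keto-dioxinone 6-[1-chloro-3-(2-methyl-1,3-dioxolan-2-yl)-2-oxopropyl]-2,2-dimethyl-4H-1,3-dioxin-4-one
Product: 7 enol ether 6-[(1Z)-1-chloro-2-methoxy-3-(2-methyl-1,3-dioxolan-2-yl)prop-1-en-1-yl]-2,2-dimethyl-4H-1,3-dioxin-4-one
Conditions: Cs2CO3 (1.5 equiv), Me2SO4 (1.3 equiv), DMF, 0 → 23 °C
Reagents that add atoms: dimethyl sulfate, COS(=O)(=O)OC
Why: This is an enolate O-alkylation in which the dissociated cesium enolate of the chlorinated C4–H should be methylated by the hard electrophile on oxygen and not on the hindered chlorine-bearing carbon, and since C7 is a ketal the C5 ketone can enolize in conjugation only toward C4, which fixes the C4=C5 enol ether.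

Step 5
Reactants: 7 enol ether 6-[(1Z)-1-chloro-2-methoxy-3-(2-methyl-1,3-dioxolan-2-yl)prop-1-en-1-yl]-2,2-dimethyl-4H-1,3-dioxin-4-one; 8 methyl orsellinate (methyl 2,4-dihydroxy-6-methylbenzoate)
Product: 10 ketal aryl ester methyl 4-{[(4Z)-4-chloro-5-methoxy-6-(2-methyl-1,3-dioxolan-2-yl)-3-oxohex-4-enoyl]oxy}-2-hydroxy-6-methylbenzoate, via acylketene 9 (not isolated)
Conditions: 8 (1.5 equiv), toluene, 4 Å MS, 110 °C, N2 sweep
Reagents that add atoms: none
Why: Thermal retro-[4+2] loss of acetone gives acylketene 9, which should be captured under neutral conditions by the free 4-OH of 8 (the 2-OH is hydrogen-bonded to the ester and less nucleophilic) in the known acylketene route to aryl β-keto esters, while the methyl cap on the C5 oxygen blocks cyclization to a 4-hydroxy-2-pyranone.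

Step 6
Reactants: 10 ketal aryl ester methyl 4-{[(4Z)-4-chloro-5-methoxy-6-(2-methyl-1,3-dioxolan-2-yl)-3-oxohex-4-enoyl]oxy}-2-hydroxy-6-methylbenzoate
Product: 11 methyl 4-{[(4Z)-4-chloro-5-methoxy-3,7-dioxooct-4-enoyl]oxy}-2-hydroxy-6-methylbenzoate
Conditions: PPTS (0.3 equiv), acetone/H2O (20:1), 50 °C; crude product taken on directly
Reagents that add atoms: water, O
Why: Acid-catalysed ketal hydrolysis with transketalization to acetone under pyridinium buffering should free the C7 ketone, while the vinylogous ester (C3 carbonyl–C4=C5–OMe), deactivated toward protonation by the C4 chlorine, and the aryl ester should survive this mild acidity.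

Step 7
Reactants: 11 methyl 4-{[(4Z)-4-chloro-5-methoxy-3,7-dioxooct-4-enoyl]oxy}-2-hydroxy-6-methylbenzoate
Product: 14 methyl 4-[(3-chloro-2-hydroxy-4-methoxy-6-methylbenzoyl)oxy]-2-hydroxy-6-methylbenzoate, via cyclic aldol adduct 12 (not isolated), via cyclohexadienone 13 (not isolated)
Conditions: Et3N (0.5 equiv), 4 Å MS, CH2Cl2, 0 → 23 °C; then AcOH
Reagents that add atoms: none
Why: Triethylamine should reversibly deprotonate only C2, the most acidic CH of 11 (between the aryl ester and the C3 ketone), and this enolate adds to the C7 methyl ketone to form the ring B C1–C6 bond in aldol adduct 12; E1cB loss of the tertiary hydroxyl gives cross-conjugated dienone 13, which tautomerizes through its doubly activated C6 methylene to the phenol, so aromatization makes the sequence irreversible. The closest known reaction type is the biomimetic intramolecular aldol condensation and aromatization of 3,5,7-tricarbonyl esters to orsellinates, a Knoevenagel-type closure of a β-keto ester onto a ketone. Ring B closes in the 6-(enolendo)-exo-trig mode, with the C2=C3 enolate bond inside and the C7 carbonyl outside the forming ring. No stereocenter is set: the two stereocenters of 12 are erased on aromatization, and the Z geometry of the C4=C5 bond, which holds C3 and C6 cis, is absorbed into the arene. The selectivity needed is aldol closure (C2 onto C7) over Claisen closure (C6 onto the aryl ester C1 with loss of ring A phenoxide) and over lactonization to a 4-hydroxy-2-pyranone; the first should be secured by the greater acidity of C2–H over C6–H under a weak amine base, the C2 enolate also deactivating the ester, and the second by the methyl cap on the C5 oxygen, which sits trans to C3. The dry, non-nucleophilic medium means that any E1cB loss of ring A phenoxide to an acylketene should simply be reversed by recapture.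

**Compound list**
1 | ethyl 2-(2-methyl-1,3-dioxolan-2-yl)acetate | CCOC(=O)CC1(C)OCCO1 | starting material
2 | N-methoxy-N-methyl-2-(2-methyl-1,3-dioxolan-2-yl)acetamide | CON(C)C(=O)CC1(C)OCCO1 | intermediate
3 | 2,2,6-trimethyl-4H-1,3-dioxin-4-one | CC1=CC(=O)OC(C)(C)O1 | starting material
4 | lithium 2,2-dimethyl-6-methylidene-6H-1,3-dioxin-4-olate (dienolate of 3) | [Li+].[O-]C1=CC(=C)OC(C)(C)O1 | intermediate (not isolated)
5 | 2,2-dimethyl-6-[3-(2-methyl-1,3-dioxolan-2-yl)-2-oxopropyl]-4H-1,3-dioxin-4-one | CC1(C)OC(=O)C=C(CC(=O)CC2(C)OCCO2)O1 | intermediate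
6 | 6-[1-chloro-3-(2-methyl-1,3-dioxolan-2-yl)-2-oxopropyl]-2,2-dimethyl-4H-1,3-dioxin-4-one (racemic) | CC1(C)OC(=O)C=C(C(Cl)C(=O)CC2(C)OCCO2)O1 | intermediate
7 | 6-[(1Z)-1-chloro-2-methoxy-3-(2-methyl-1,3-dioxolan-2-yl)prop-1-en-1-yl]-2,2-dimethyl-4H-1,3-dioxin-4-one | CC1(C)OC(=O)C=C(O1)/C(Cl)=C(/OC)CC2(C)OCCO2 | intermediate
8 | methyl orsellinate (methyl 2,4-dihydroxy-6-methylbenzoate) | COC(=O)c1c(C)cc(O)cc1O | starting material
9 | (4Z)-4-chloro-5-methoxy-6-(2-methyl-1,3-dioxolan-2-yl)hexa-1,4-diene-1,3-dione (acylketene) | O=C=CC(=O)/C(Cl)=C(/OC)CC1(C)OCCO1 | intermediate (not isolated)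
10 | methyl 4-{[(4Z)-4-chloro-5-methoxy-6-(2-methyl-1,3-dioxolan-2-yl)-3-oxohex-4-enoyl]oxy}-2-hydroxy-6-methylbenzoate | COC(=O)c1c(C)cc(OC(=O)CC(=O)/C(Cl)=C(/OC)CC2(C)OCCO2)cc1O | intermediate
11 | methyl 4-{[(4Z)-4-chloro-5-methoxy-3,7-dioxooct-4-enoyl]oxy}-2-hydroxy-6-methylbenzoate | COC(=O)c1c(C)cc(OC(=O)CC(=O)/C(Cl)=C(/OC)CC(C)=O)cc1O | intermediate
12 | methyl 4-{[(3-chloro-6-hydroxy-4-methoxy-6-methyl-2-oxocyclohex-3-en-1-yl)carbonyl]oxy}-2-hydroxy-6-methylbenzoate (diastereomer mixture) | COC(=O)c1c(C)cc(OC(=O)C2C(=O)C(Cl)=C(OC)CC2(C)O)cc1O | intermediate (not isolated)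
13 | methyl 4-{[(5-chloro-4-methoxy-2-methyl-6-oxocyclohexa-1,4-dien-1-yl)carbonyl]oxy}-2-hydroxy-6-methylbenzoate | COC(=O)c1c(C)cc(OC(=O)C2=C(C)CC(OC)=C(Cl)C2=O)cc1O | intermediate (not isolated)
14 | methyl 4-[(3-chloro-2-hydroxy-4-methoxy-6-methylbenzoyl)oxy]-2-hydroxy-6-methylbenzoate | COC(=O)c1c(C)cc(OC(=O)c2c(C)cc(OC)c(Cl)c2O)cc1O | target

**Step count**
Total steps: 7. Longest linear sequence: 7 steps (1 → 2 → 5 → 6 → 7 → 10 → 11 → 14); 3 and 8 enter as purchased materials.

**Steps most likely to fail, with fallbacks**

Step 7 (fold). Claisen-type closure from C6 onto the aryl ester, or irreversible loss of the ring A phenoxide, may outrun the aldol closure, and slow E-to-Z equilibration of the enol ether may stall it. The fallback separates the fold from the depside link. It sets out from 7: thermolysis in toluene at 110 °C with allyl alcohol should give allyl (4Z)-4-chloro-5-methoxy-6-(2-methyl-1,3-dioxolan-2-yl)-3-oxohex-4-enoate F1. Ketal cleavage with PPTS in wet acetone should give allyl (4Z)-4-chloro-5-methoxy-3,7-dioxooct-4-enoate F2. The same triethylamine fold, now without a good leaving group at C1, should give allyl 3-chloro-2-hydroxy-4-methoxy-6-methylbenzoate F3. Deallylation with catalytic Pd(PPh3)4 and morpholine in THF should give 3-chloro-2-hydroxy-4-methoxy-6-methylbenzoic acid F4. Coupling of F4 with 8 at its 4-OH through the mixed anhydride formed with trifluoroacetic anhydride in toluene (the usual depside esterification) comes back to the route at 14.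

Step 6 (ketal cleavage). Hydrolysis of the C5 methyl enol ether may compete with ketal cleavage, and acid may drive O-cyclization of the unmasked 1,5-dicarbonyl. The fallback accepts the loss of the methyl group and installs it after the fold. It sets out from 10: aqueous HCl in THF should remove both masks to give methyl 4-[(4-chloro-3,5,7-trioxooctanoyl)oxy]-2-hydroxy-6-methylbenzoate F5. The triethylamine fold of this free tricarbonyl chain should give methyl 4-[(3-chloro-2,4-dihydroxy-6-methylbenzoyl)oxy]-2-hydroxy-6-methylbenzoate F6. Ring B 4-OH is the only phenol not hydrogen-bonded to an ester carbonyl, so methylation with trimethylsilyldiazomethane in toluene/methanol should be selective and comes back to the route at 14.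

Step 5 (acylketene capture). Capture of the acylketene by the weakly nucleophilic phenol may be slow, which would allow ketene dimerization, attack by the enol-ether oxygen, reversal of ester formation at 110 °C, or acylation at the chelated 2-OH. The fallback moves the ester formation to room temperature. It sets out from 7: thermolysis with 2-methylpropane-2-thiol (toluene, sealed tube, 110 °C), a much faster ketene trap, should give S-tert-butyl (4Z)-4-chloro-5-methoxy-6-(2-methyl-1,3-dioxolan-2-yl)-3-oxohex-4-enethioate F7. Thiophilic activation with silver trifluoroacetate (CF3CO2Ag) in THF at 23 °C in the presence of 8 should transfer the acyl group to the 4-OH and comes back to the route at 10.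

Further compounds
F1 | step 7 | allyl (4Z)-4-chloro-5-methoxy-6-(2-methyl-1,3-dioxolan-2-yl)-3-oxohex-4-enoate | C=CCOC(=O)CC(=O)/C(Cl)=C(/OC)CC1(C)OCCO1
F2 | step 7 | allyl (4Z)-4-chloro-5-methoxy-3,7-dioxooct-4-enoate | C=CCOC(=O)CC(=O)/C(Cl)=C(/OC)CC(C)=O
F3 | step 7 | allyl 3-chloro-2-hydroxy-4-methoxy-6-methylbenzoate | C=CCOC(=O)c1c(C)cc(OC)c(Cl)c1O
F4 | step 7 | 3-chloro-2-hydroxy-4-methoxy-6-methylbenzoic acid | OC(=O)c1c(C)cc(OC)c(Cl)c1O
F5 | step 6 | methyl 4-[(4-chloro-3,5,7-trioxooctanoyl)oxy]-2-hydroxy-6-methylbenzoate (racemic) | COC(=O)c1c(C)cc(OC(=O)CC(=O)C(Cl)C(=O)CC(C)=O)cc1O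
F6 | step 6 | methyl 4-[(3-chloro-2,4-dihydroxy-6-methylbenzoyl)oxy]-2-hydroxy-6-methylbenzoate | COC(=O)c1c(C)cc(OC(=O)c2c(C)cc(O)c(Cl)c2O)cc1O
F7 | step 5 | S-tert-butyl (4Z)-4-chloro-5-methoxy-6-(2-methyl-1,3-dioxolan-2-yl)-3-oxohex-4-enethioate | CC(C)(C)SC(=O)CC(=O)/C(Cl)=C(/OC)CC1(C)OCCO1
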